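**Retrosynthetic overview**

- The strategy rests on ring B, a hydroquinone whose hydroxyl-bearing carbon C-2 lies between C-1 (diaryl ether oxygen) and C-3 (the (CH2)14 chain). The 21-membered ring bridges C-1 and C-3 across that carbon.
- Target 21 comes from the bis(methyl ether) 20 by BBr3 demethylation. 20 comes from chromium carbene 18 by an intramolecular Dötz benzannulation that builds ring B (two vinyl carbons, carbene carbon, two alkyne carbons, one CO) and the macrocycle in one operation.
- 18 comes from the (Z)-2-bromovinyl aryl ether 13 (Br/Li exchange, Cr(CO)6, O-methylation), and 13 from phenol 11 and 1,2-dibromoethene.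
- 11 comes from ester 7 (partial reduction, Ohira-Bestmann alkynylation, desilylation). 7 comes from a Negishi coupling of aryl bromide 5 with the zinc reagent of bromo ester 3, itself made from pentadecanolide 1.
- Ring order: ring A is bought; ring B and the 21-membered ring are formed last and together.

Key step: step 10

Remark: 1,2-dibromoethene is taken as the commercial cis/trans mixture, of which the cis isomer is expected to deliver bromoacetylene; ring B is numbered C-1 (aryloxy), C-2 (OH), C-3 (chain), C-5 (OH).

**Route**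

Step 1
Reactants: 1 omega-pentadecalactone (oxacyclohexadecan-2-one)
Product: 2 15-bromopentadecanoic acid
Conditions: HBr (33% in AcOH), cat. H2SO4, 80 °C
Reagents that add atoms: hydrogen bromide, Br
Why: Acid-promoted lactone ring opening, in which bromide displaces the protonated primary alkyl oxygen by SN2, is a standard way to omega-bromo acids.

Step 2
Reactants: 2 15-bromopentadecanoic acid
Product: 3 methyl 15-bromopentadecanoate
Conditions: MeOH, cat. H2SO4, reflux
Reagents that add atoms: methanol, CO
Why: Fischer esterification in excess methanol should go to completion while the primary bromide is untouched.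

Step 3
Reactants: 4 3-bromo-5-methoxyphenol
Product: 5 (3-bromo-5-methoxyphenoxy)(tert-butyl)dimethylsilane
Conditions: TBSCl, imidazole, DMF, rt
Reagents that add atoms: tert-butyldimethylsilyl chloride, CC(C)(C)[Si](C)(C)Cl
Why: Imidazole-promoted silylation masks the acidic phenol, which would otherwise quench the alkylzinc reagent of the next step.

Step 4
Reactants: 3 methyl 15-bromopentadecanoate; 5 (3-bromo-5-methoxyphenoxy)(tert-butyl)dimethylsilane
Product: 7 methyl 15-[3-(tert-butyldimethylsilyloxy)-5-methoxyphenyl]pentadecanoate, via alkylzinc bromide 6 (not isolated)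
Conditions: 3, Zn dust, LiCl, cat. I2, THF, 50 °C; then 5, Pd(OAc)2 (2 mol%), SPhos (4 mol%), THF, rt to 50 °C
Reagents that add atoms: none
Why: Negishi sp3-sp2 coupling: LiCl-assisted zinc insertion into the primary bromide tolerates the ester, and the Pd/SPhos catalyst should couple the primary alkylzinc with the aryl bromide faster than beta-hydride elimination.

Step 5
Reactants: 7 methyl 15-[3-(tert-butyldimethylsilyloxy)-5-methoxyphenyl]pentadecanoate
Product: 8 15-[3-(tert-butyldimethylsilyloxy)-5-methoxyphenyl]pentadecanal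
Conditions: i-Bu2AlH (1.1 equiv), CH2Cl2, −78 °C; MeOH quench, aq. KNaC4H4O6
Reagents that add atoms: none
Why: Partial reduction of a methyl ester with i-Bu2AlH at low temperature stops at the aluminium hemiacetal, which releases the aldehyde only on work-up.

Step 6
Reactants: 8 15-[3-(tert-butyldimethylsilyloxy)-5-methoxyphenyl]pentadecanal; 9 dimethyl (1-diazo-2-oxopropyl)phosphonate
Product: 11 3-(hexadec-15-yn-1-yl)-5-methoxyphenol, via silyl ether alkyne 10 (not isolated)
Conditions: K2CO3 (3 equiv), MeOH/THF, 0 °C to rt, then 40 °C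
Reagents that add atoms: none
Why: Ohira-Bestmann (Seyferth-Gilbert) homologation converts the aldehyde into the terminal alkyne through the diazoalkene and alkylidene carbene, and continued exposure to K2CO3 in methanol should methanolyse the aryl silyl ether.

Step 7
Reactants: 11 3-(hexadec-15-yn-1-yl)-5-methoxyphenol; 12 1,2-dibromoethene (cis/trans mixture)
Product: 13 1-{[(Z)-2-bromoethenyl]oxy}-3-(hexadec-15-yn-1-yl)-5-methoxybenzene
Conditions: Cs2CO3 (2.5 equiv), 12 (5 equiv), DMF, 60 °C, argon, closed vessel
Reagents that add atoms: none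
Why: Elimination-addition: base-induced anti loss of HBr from the dibromoethene gives bromoacetylene, to whose unsubstituted carbon the phenoxide adds, and anti protonation of the alpha-bromovinyl anion sets the Z geometry (nucleophilic addition to a haloalkyne).

Step 8
Reactants: 13 1-{[(Z)-2-bromoethenyl]oxy}-3-(hexadec-15-yn-1-yl)-5-methoxybenzene; 14 chromium hexacarbonyl
Product: 17 tetramethylammonium pentacarbonyl{(2Z)-3-[3-(hexadec-15-yn-1-yl)-5-methoxyphenoxy]-1-oxidoprop-2-en-1-ylidene}chromate, via dilithio species 15 (not isolated), via dilithium acylchromate 16 (not isolated)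
Conditions: t-BuLi (3.05 equiv), THF, −78 °C (13 added slowly to the base); Cr(CO)6 (1.0 equiv), −78 to −20 °C; aq. Me4NBr, CH2Cl2 extraction
Reagents that add atoms: tetramethylammonium bromide, C[N+](C)(C)C.[Br-]
Why: First half of the Fischer carbene synthesis: inverse addition lets t-BuLi remove the alkyne proton and effect Br/Li exchange with retention, the cis beta-aryloxyvinyllithium (no anti-disposed leaving group) is expected to add to a CO ligand of the single equivalent of Cr(CO)6 in preference to the far less nucleophilic acetylide, and the aqueous ammonium salt reprotonates the acetylide while exchanging the cation.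

Step 9
Reactants: 17 tetramethylammonium acylchromate from step 8
Product: 18 pentacarbonyl{(2Z)-3-[3-(hexadec-15-yn-1-yl)-5-methoxyphenoxy]-1-methoxyprop-2-en-1-ylidene}chromium
Conditions: MeOTf (1.3 equiv), CH2Cl2, 0 °C; rapid filtration through silica under argon
Reagents that add atoms: methyl trifluoromethanesulfonate, COS(=O)(=O)C(F)(F)F
Why: O-alkylation of the acylmetalate oxygen by a hard methylating agent is the standard second half of the Fischer carbene synthesis and now meets a neutral terminal alkyne that cannot be C-methylated.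

Step 10
Reactants: 18 pentacarbonyl{(2Z)-3-[3-(hexadec-15-yn-1-yl)-5-methoxyphenoxy]-1-methoxyprop-2-en-1-ylidene}chromium
Product: 20 1^5,3^5-dimethoxy-2-oxa-1(1,3),3(1,3)-dibenzenacycloheptadecaphan-3^2-ol (21-membered diaryl ether; ring B a 4-methoxyphenol with OH at C-2, ring A a methyl ether), via tricarbonylchromium arene complex 19 (not isolated)
Conditions: benzene, 75 °C, syringe-pump addition to 0.002 M, argon; then air, CH2Cl2, rt, filtration through silica
Reagents that add atoms: none
Why: Proposed new method: thermal loss of one CO from chromium frees a site at which the tethered terminal alkyne binds and inserts into the Cr=C bond with its CH carbon bonding to the carbene carbon, CO insertion then gives a chromium-bound dienylketene, and 6-pi electrocyclization of the ketene carbon onto the aryloxy-bearing vinyl carbon followed by enolization gives the 4-methoxyphenol; the closest known reaction type is the intramolecular Dötz benzannulation of alkenyl Fischer carbene complexes that carry the alkyne on a carbon tether at the beta carbon, which gives meta-bridged cyclophane phenols, whereas a tether joined through a beta-aryloxy oxygen has not been shown. Ring B is closed by this [3+2+1] assembly ending in the electrocyclization, and the macrocycle is closed at the alkyne insertion as a 23-membered loop that becomes the 21-membered meta-bridge once the CO-derived carbon links the chain-bearing carbon to the aryloxy-bearing carbon. No stereocentre is formed, the Z geometry of the vinyl ether is lost on aromatization, and the push-pull character of the beta-aryloxyvinyl carbene should let either alkene geometry reach the reactive conformer. The step needs the chain-bearing alkyne carbon to end next to the new C-OH carbon, which the strong preference of terminal alkynes for bonding to the carbene carbon through their unsubstituted end secures and the long unstrained tether does not oppose. It also needs ring closure to beat oligomerization and CO insertion to beat CO-free cyclopentannulation, for which slow addition at high dilution, a non-coordinating solvent and the only weakly donating aryloxy group are relied on.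

Step 11
Reactants: 20 macrocyclic bis(methyl ether) phenol from step 10
Product: 21 2-oxa-1(1,3),3(1,3)-dibenzenacycloheptadecaphane-1^5,3^2,3^5-triol (target CNP0393720.0)
Conditions: BBr3 (6 equiv), CH2Cl2, −78 °C to rt; aq. NaHCO3/Na2S2O4 work-up under argon
Reagents that add atoms: none
Why: BBr3 ether cleavage (Lewis acid complexation, then bromide SN2 at the methyl groups) should remove both aryl methyl ethers while the diaryl ether, which offers no sp3 carbon for attack, stays intact.

**Compound list**

1 | omega-pentadecalactone (oxacyclohexadecan-2-one) | O=C1CCCCCCCCCCCCCCO1 | starting material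
2 | 15-bromopentadecanoic acid | OC(=O)CCCCCCCCCCCCCCBr | intermediate
3 | methyl 15-bromopentadecanoate | COC(=O)CCCCCCCCCCCCCCBr | intermediate
4 | 3-bromo-5-methoxyphenol | COc1cc(O)cc(Br)c1 | starting material
5 | (3-bromo-5-methoxyphenoxy)(tert-butyl)dimethylsilane | COc1cc(O[Si](C)(C)C(C)(C)C)cc(Br)c1 | intermediate
6 | (15-methoxy-15-oxopentadecyl)zinc bromide | COC(=O)CCCCCCCCCCCCCC[Zn]Br | intermediate
7 | methyl 15-[3-(tert-butyldimethylsilyloxy)-5-methoxyphenyl]pentadecanoate | COC(=O)CCCCCCCCCCCCCCc1cc(OC)cc(O[Si](C)(C)C(C)(C)C)c1 | intermediate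
8 | 15-[3-(tert-butyldimethylsilyloxy)-5-methoxyphenyl]pentadecanal | O=CCCCCCCCCCCCCCCc1cc(OC)cc(O[Si](C)(C)C(C)(C)C)c1 | intermediate
9 | dimethyl (1-diazo-2-oxopropyl)phosphonate | CC(=O)C(=[N+]=[N-])P(=O)(OC)OC | starting material
10 | tert-butyl[3-(hexadec-15-yn-1-yl)-5-methoxyphenoxy]dimethylsilane | C#CCCCCCCCCCCCCCCc1cc(OC)cc(O[Si](C)(C)C(C)(C)C)c1 | intermediate
11 | 3-(hexadec-15-yn-1-yl)-5-methoxyphenol | C#CCCCCCCCCCCCCCCc1cc(O)cc(OC)c1 | intermediate
12 | 1,2-dibromoethene (cis/trans mixture) | BrC=CBr | starting material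
13 | 1-{[(Z)-2-bromoethenyl]oxy}-3-(hexadec-15-yn-1-yl)-5-methoxybenzene | COc1cc(O/C=C\Br)cc(CCCCCCCCCCCCCCC#C)c1 | intermediate
14 | chromium hexacarbonyl | O=C=[Cr](=C=O)(=C=O)(=C=O)(=C=O)=C=O | starting material
15 | dilithio species: lithium acetylide and (Z)-2-aryloxyvinyllithium in one molecule | COc1cc(O/C=C\[Li])cc(CCCCCCCCCCCCCCC#C[Li])c1 | intermediate
16 | dilithium acylchromate (lithium acetylide end, lithium pentacarbonyl acylchromate end) | [Li+].[O-]C(/C=C\Oc1cc(OC)cc(CCCCCCCCCCCCCCC#C[Li])c1)=[Cr](=C=O)(=C=O)(=C=O)(=C=O)=C=O | intermediate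
17 | tetramethylammonium pentacarbonyl{(2Z)-3-[3-(hexadec-15-yn-1-yl)-5-methoxyphenoxy]-1-oxidoprop-2-en-1-ylidene}chromate | C[N+](C)(C)C.[O-]C(/C=C\Oc1cc(OC)cc(CCCCCCCCCCCCCCC#C)c1)=[Cr](=C=O)(=C=O)(=C=O)(=C=O)=C=O | intermediate
18 | pentacarbonyl{(2Z)-3-[3-(hexadec-15-yn-1-yl)-5-methoxyphenoxy]-1-methoxyprop-2-en-1-ylidene}chromium | COC(/C=C\Oc1cc(OC)cc(CCCCCCCCCCCCCCC#C)c1)=[Cr](=C=O)(=C=O)(=C=O)(=C=O)=C=O | intermediate
19 | tricarbonylchromium complex of 20, the Cr(CO)3 unit eta-6 bound to ring B (written as two parts) | COc1cc2cc(c1)Oc1cc(OC)cc(c1O)CCCCCCCCCCCCCC2.O=C=[Cr](=C=O)=C=O | intermediate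
20 | 1^5,3^5-dimethoxy-2-oxa-1(1,3),3(1,3)-dibenzenacycloheptadecaphan-3^2-ol | COc1cc2cc(c1)Oc1cc(OC)cc(c1O)CCCCCCCCCCCCCC2 | intermediate
21 | 2-oxa-1(1,3),3(1,3)-dibenzenacycloheptadecaphane-1^5,3^2,3^5-triol (CNP0393720.0) | Oc1cc2cc(c1)Oc1cc(O)cc(c1O)CCCCCCCCCCCCCC2 | target

**Step count**

Total step count: 11.
Longest linear sequence: 10 steps (steps 1, 2, 4, 5, 6, 7, 8, 9, 10, 11, from lactone 1); step 3 is the one-step side branch from 4.

**Steps most likely to fail**

1. Step 10 (macrocyclizing benzannulation).
- What may go wrong: intermolecular alkyne insertion could outrun ring closure and give oligomers. The donor-substituted vinylcarbene could cyclize without CO insertion, to five-membered-ring products. The oxygen-chelated tetracarbonyl species could decompose before the alkyne is taken up.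
- Fallback (sets out from 5, returns at 21, known chemistry only): both arenes are bought and the 21-membered ring is closed by olefin metathesis. 8-Bromooct-1-ene is converted with Zn dust and LiCl in THF into oct-7-en-1-ylzinc bromide F1. Negishi coupling of F1 with 5 (Pd(OAc)2, SPhos) should give tert-butyl[3-methoxy-5-(oct-7-en-1-yl)phenoxy]dimethylsilane F2, and Bu4NF frees 3-methoxy-5-(oct-7-en-1-yl)phenol F3. A second portion of F1 is coupled with an excess of bought 1,3-dibromo-2,5-dimethoxybenzene to give 1-bromo-2,5-dimethoxy-3-(oct-7-en-1-yl)benzene F4. Ullmann ether synthesis of F3 with F4 (CuI, picolinic acid, K3PO4, DMSO, 90 °C) should give 1-[2,5-dimethoxy-3-(oct-7-en-1-yl)phenoxy]-3-methoxy-5-(oct-7-en-1-yl)benzene F5. Ring-closing metathesis (second-generation Grubbs catalyst, CH2Cl2, 0.001 M, 40 °C) closes the 21-membered cycloalkene tri-O-methyl ether F6 as an E/Z mixture. Hydrogenation (H2, Pd/C, EtOAc) gives the saturated tri-O-methyl ether of the target F7, and BBr3 as in step 11 then gives 21.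

2. Step 8 (acylchromate formation).
- What may go wrong: the alkyne proton could quench the vinyllithium before the base removes it. The cis beta-aryloxyvinyllithium could lose lithium aryloxide on warming. The acetylide could compete for Cr(CO)6 and give a doubly metallated product.
- Fallback (sets out from 11, returns at 20): the carbon-chromium bond is made with reversed polarity, so that no organolithium meets the alkyne. Oxa-Michael addition of 11 to methyl propiolate (cat. DABCO, CH2Cl2) should give methyl (2E)-3-[3-(hexadec-15-yn-1-yl)-5-methoxyphenoxy]prop-2-enoate F8. LiOH in THF/water gives (2E)-3-[3-(hexadec-15-yn-1-yl)-5-methoxyphenoxy]prop-2-enoic acid F9, and 1-chloro-N,N,2-trimethylprop-1-en-1-amine converts it under neutral conditions into (2E)-3-[3-(hexadec-15-yn-1-yl)-5-methoxyphenoxy]prop-2-enoyl chloride F10. Cr(CO)6 is reduced with NaC10H8 (sodium naphthalenide) in THF at −78 °C to disodium pentacarbonylchromate F11, which is acylated by F10 to sodium pentacarbonyl{(2E)-3-[3-(hexadec-15-yn-1-yl)-5-methoxyphenoxy]-1-oxidoprop-2-en-1-ylidene}chromate F12. MeOTf then gives pentacarbonyl{(2E)-3-[3-(hexadec-15-yn-1-yl)-5-methoxyphenoxy]-1-methoxyprop-2-en-1-ylidene}chromium F13, the E isomer of 18, which is cyclized under the conditions of step 10 through 19 to 20.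

3. Step 7 (bromovinyl ether formation).
- What may go wrong: bromoacetylene could form too slowly under carbonate base or be lost as a volatile, air-sensitive gas. The product could lose HBr to the aryl ynol ether and take up a second phenoxide, giving a 1,2-bis(aryloxy)ethene.
- Fallback (sets out from 11, returns at 13): the vinyl ether is built first and the bromine introduced afterwards. 11 is alkylated with excess 1,2-dibromoethane (K2CO3, MeCN, reflux) to 1-(2-bromoethoxy)-3-(hexadec-15-yn-1-yl)-5-methoxybenzene F14. KOt-Bu in THF at 0 °C eliminates HBr to 1-(ethenyloxy)-3-(hexadec-15-yn-1-yl)-5-methoxybenzene F15. Titration with Br2 (1.0 equiv, CH2Cl2, −78 °C), to which the enol ether should respond far faster than the alkyne or the arene, gives racemic 1-(1,2-dibromoethoxy)-3-(hexadec-15-yn-1-yl)-5-methoxybenzene F16. F16 loses HBr with Et3N on warming to give 13, the Z isomer being expected to predominate as with alkyl analogues.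

**Further compounds**

F1 | step 10 | oct-7-en-1-ylzinc bromide | C=CCCCCCC[Zn]Br
F2 | step 10 | tert-butyl[3-methoxy-5-(oct-7-en-1-yl)phenoxy]dimethylsilane | COc1cc(O[Si](C)(C)C(C)(C)C)cc(CCCCCCC=C)c1
F3 | step 10 | 3-methoxy-5-(oct-7-en-1-yl)phenol | COc1cc(O)cc(CCCCCCC=C)c1
F4 | step 10 | 1-bromo-2,5-dimethoxy-3-(oct-7-en-1-yl)benzene | COc1cc(Br)c(OC)c(CCCCCCC=C)c1
F5 | step 10 | 1-[2,5-dimethoxy-3-(oct-7-en-1-yl)phenoxy]-3-methoxy-5-(oct-7-en-1-yl)benzene | COc1cc(Oc2cc(OC)cc(CCCCCCC=C)c2OC)cc(CCCCCCC=C)c1
F6 | step 10 | 21-membered cycloalkene tri-O-methyl ether (E/Z mixture, C=C in the middle of the 14-carbon bridge) | COc1cc2cc(c1)Oc1cc(OC)cc(c1OC)CCCCCCC=CCCCCCC2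
F7 | step 10 | 1^5,3^2,3^5-trimethoxy-2-oxa-1(1,3),3(1,3)-dibenzenacycloheptadecaphane (tri-O-methyl ether of 21) | COc1cc2cc(c1)Oc1cc(OC)cc(c1OC)CCCCCCCCCCCCCC2
F8 | step 8 | methyl (2E)-3-[3-(hexadec-15-yn-1-yl)-5-methoxyphenoxy]prop-2-enoate | COC(=O)/C=C/Oc1cc(OC)cc(CCCCCCCCCCCCCCC#C)c1
F9 | step 8 | (2E)-3-[3-(hexadec-15-yn-1-yl)-5-methoxyphenoxy]prop-2-enoic acid | OC(=O)/C=C/Oc1cc(OC)cc(CCCCCCCCCCCCCCC#C)c1
F10 | step 8 | (2E)-3-[3-(hexadec-15-yn-1-yl)-5-methoxyphenoxy]prop-2-enoyl chloride | ClC(=O)/C=C/Oc1cc(OC)cc(CCCCCCCCCCCCCCC#C)c1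
F11 | step 8 | disodium pentacarbonylchromate | [Na+].[Na+].O=C=[Cr-2](=C=O)(=C=O)(=C=O)=C=O
F12 | step 8 | sodium pentacarbonyl{(2E)-3-[3-(hexadec-15-yn-1-yl)-5-methoxyphenoxy]-1-oxidoprop-2-en-1-ylidene}chromate | [Na+].[O-]C(/C=C/Oc1cc(OC)cc(CCCCCCCCCCCCCCC#C)c1)=[Cr](=C=O)(=C=O)(=C=O)(=C=O)=C=O
F13 | step 8 | pentacarbonyl{(2E)-3-[3-(hexadec-15-yn-1-yl)-5-methoxyphenoxy]-1-methoxyprop-2-en-1-ylidene}chromium | COC(/C=C/Oc1cc(OC)cc(CCCCCCCCCCCCCCC#C)c1)=[Cr](=C=O)(=C=O)(=C=O)(=C=O)=C=O
F14 | step 7 | 1-(2-bromoethoxy)-3-(hexadec-15-yn-1-yl)-5-methoxybenzene | COc1cc(OCCBr)cc(CCCCCCCCCCCCCCC#C)c1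
F15 | step 7 | 1-(ethenyloxy)-3-(hexadec-15-yn-1-yl)-5-methoxybenzene | COc1cc(OC=C)cc(CCCCCCCCCCCCCCC#C)c1
F16 | step 7 | 1-(1,2-dibromoethoxy)-3-(hexadec-15-yn-1-yl)-5-methoxybenzene (racemic) | COc1cc(OC(Br)CBr)cc(CCCCCCCCCCCCCCC#C)c1
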